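Ring C is cut first, at C2–C3 together with C3–H. C2 is a plain CH2 bonded only to O1 and C3, so it can be read as the methyl carbon of a ring-A aryl methyl ether joined to the carbon between the C4 carbonyl and ring B. The precursor is therefore a 2-methoxyaryl alpha-aryl-alpha-diazoketone.
The next cuts are the diazo group (back to the deoxybenzoin), C4–C4a (ring-A aryl Grignard reagent plus ring-B arylacetaldehyde) and C3–C4 (one-carbon Wittig homologation of the ring-B aldehyde). In ring B they are C5'–C(quaternary) (aromatic Claisen shift from O4') and O4'–CH3.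
Forward: ring B is dressed on 2,3,4-trihydroxybenzaldehyde, lengthened by one carbon, coupled with ring A, oxidised and diazotised. Ring C, the only ring that is built, closes in the penultimate step, and desilylation ends the route.
C3 (R), the only stereocentre, is set in the ring closure by the chiral dirhodium carboxylate and afterwards meets only neutral or weakly acidic media.

Key step: step 11

Assumption: the sense of induction of Rh2(S-PTAD)4 (dirhodium tetrakis[(S)-(1-adamantyl)(phthalimido)acetate]) in this closure cannot be derived safely from models, so the S catalyst is written as the one that gives (3R). If the first run shows the opposite sense, the equally available Rh2(R-PTAD)4 takes its place with nothing else changed.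

Step 1
Reactants: 1 2,3,4-trihydroxybenzaldehyde; 2 prenyl bromide (1-bromo-3-methylbut-2-ene)
Product: 3 2,3-dihydroxy-4-(3-methylbut-2-en-1-yloxy)benzaldehyde
Conditions: NaHCO3 (1.5 equiv), DMF, 40 °C, Ar
Reagents that add atoms: none
Why: Williamson etherification under weak-base control should touch only the 4-OH, which is para to the formyl group and therefore the most acidic, while the 2-OH is tied up in a hydrogen bond to the aldehyde and the 3-OH stays protonated, the same logic that makes 4-selective alkylation of 2,4- and 3,4-dihydroxybenzaldehydes routine.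

Step 2
Reactants: 3 2,3-dihydroxy-4-(3-methylbut-2-en-1-yloxy)benzaldehyde
Product: 5 2,3,4-trihydroxy-5-(2-methylbut-3-en-2-yl)benzaldehyde, via ortho-dienone 4 (not isolated)
Conditions: PhNEt2, 200 °C (sealed vial, microwave), 45 min, Ar
Reagents that add atoms: none
Why: Aromatic Claisen rearrangement: the [3,3] shift turns the prenyl unit round and delivers its tertiary carbon to C5, the only position ortho to O4 that carries hydrogen, so dienone 4 can tautomerise to phenol 5, and the basic solvent together with a short heating time holds back ring closure of the new phenol onto the alkene and the abnormal Claisen pathway.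

Step 3
Reactants: 5 2,3,4-trihydroxy-5-(2-methylbut-3-en-2-yl)benzaldehyde
Product: 6 2,3-dihydroxy-4-methoxy-5-(2-methylbut-3-en-2-yl)benzaldehyde
Conditions: MeI (1.1 equiv), Li2CO3 (1.2 equiv), DMF, 45 °C, Ar
Reagents that add atoms: iodomethane, CI
Why: Acidity-controlled Williamson methylation: Li2CO3 ionises only the 4-OH (para to the aldehyde), as in the 4-selective alkylation of the parent trihydroxybenzaldehyde, and the small electrophile should still reach this oxygen although it now lies next to the quaternary carbon.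

Step 4
Reactants: 6 2,3-dihydroxy-4-methoxy-5-(2-methylbut-3-en-2-yl)benzaldehyde
Product: 7 2,3-bis(tert-butyldimethylsilyloxy)-4-methoxy-5-(2-methylbut-3-en-2-yl)benzaldehyde
Conditions: TBSCl (2.6 equiv), i-Pr2NEt, DMF, rt
Reagents that add atoms: tert-butyldimethylsilyl chloride, CC(C)(C)[Si](C)(C)Cl
Why: Standard phenol silylation, well known for the parent 2,3-dihydroxy-4-methoxybenzaldehyde, puts silicon and not carbon on O2' so that no C–H bond will later sit within five-ring reach of the carbene, and it makes the late intermediates soluble in hydrocarbons.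

Step 5
Reactants: 7 2,3-bis(tert-butyldimethylsilyloxy)-4-methoxy-5-(2-methylbut-3-en-2-yl)benzaldehyde
Product: 8 1-(2-methoxyethenyl)-2,3-bis(tert-butyldimethylsilyloxy)-4-methoxy-5-(2-methylbut-3-en-2-yl)benzene (E/Z mixture)
Conditions: MeOCH2PPh3Cl, KN(SiMe3)2, THF, 0 °C; then 7, 0 °C → rt
Reagents that add atoms: (methoxymethyl)triphenylphosphonium chloride, COC[P+](c1ccccc1)(c1ccccc1)c1ccccc1.[Cl-]
Why: Wittig methoxymethylenation of a non-enolisable aromatic aldehyde is a reaction class that ortho-silyloxybenzaldehydes of this kind tolerate, and the alkene geometry is irrelevant because both isomers lead to the same aldehyde.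

Step 6
Reactants: 8 1-(2-methoxyethenyl)-2,3-bis(tert-butyldimethylsilyloxy)-4-methoxy-5-(2-methylbut-3-en-2-yl)benzene
Product: 9 2-[2,3-bis(tert-butyldimethylsilyloxy)-4-methoxy-5-(2-methylbut-3-en-2-yl)phenyl]acetaldehyde
Conditions: 2 M aq HCl, THF, rt → 40 °C; used at once
Reagents that add atoms: water, O
Why: Acid-catalysed enol ether hydrolysis (C-protonation, hydration of the oxocarbenium ion, loss of methanol) runs in dilute acid that flanked phenolic silyl ethers and the monosubstituted alkene withstand, such acid being the usual means of removing alkyl silyl ethers beside aryl ones.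

Step 7
Reactants: 10 4-bromo-3-methoxyphenol
Product: 11 (4-bromo-3-methoxyphenoxy)(tert-butyl)dimethylsilane
Conditions: TBSCl, imidazole, DMF, rt
Reagents that add atoms: tert-butyldimethylsilyl chloride, CC(C)(C)[Si](C)(C)Cl
Why: Standard silylation of an unhindered phenol is needed so that the acidic OH quenches neither the organometallic reagent of step 8 nor the carbene of step 11.

Step 8
Reactants: 11 (4-bromo-3-methoxyphenoxy)(tert-butyl)dimethylsilane; 9 2-[2,3-bis(tert-butyldimethylsilyloxy)-4-methoxy-5-(2-methylbut-3-en-2-yl)phenyl]acetaldehyde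
Product: 13 1-[4-(tert-butyldimethylsilyloxy)-2-methoxyphenyl]-2-[2,3-bis(tert-butyldimethylsilyloxy)-4-methoxy-5-(2-methylbut-3-en-2-yl)phenyl]ethan-1-ol (racemic), via aryl Grignard reagent 12 (not isolated)
Conditions: 11, Mg, I2 (trace), THF, reflux; then 9, THF, −40 → 0 °C; aq NH4Cl
Reagents that add atoms: none
Why: Grignard addition of an ortho-methoxyarylmagnesium bromide to an aldehyde forms C4–C4a, the low temperature and the modest basicity of the magnesium reagent limiting enolisation of 9, and the new carbinol centre arises as a racemate that is erased in step 9.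

Step 9
Reactants: 13 1-[4-(tert-butyldimethylsilyloxy)-2-methoxyphenyl]-2-[2,3-bis(tert-butyldimethylsilyloxy)-4-methoxy-5-(2-methylbut-3-en-2-yl)phenyl]ethan-1-ol
Product: 14 1-[4-(tert-butyldimethylsilyloxy)-2-methoxyphenyl]-2-[2,3-bis(tert-butyldimethylsilyloxy)-4-methoxy-5-(2-methylbut-3-en-2-yl)phenyl]ethan-1-one
Conditions: DMP, CH2Cl2, 0 °C → rt
Reagents that add atoms: none
Why: Dess–Martin oxidation of a secondary benzylic alcohol proceeds under near-neutral conditions that leave the silyl ethers, the alkene and the electron-rich rings alone.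

Step 10
Reactants: 14 1-[4-(tert-butyldimethylsilyloxy)-2-methoxyphenyl]-2-[2,3-bis(tert-butyldimethylsilyloxy)-4-methoxy-5-(2-methylbut-3-en-2-yl)phenyl]ethan-1-one
Product: 15 2-diazo-1-[4-(tert-butyldimethylsilyloxy)-2-methoxyphenyl]-2-[2,3-bis(tert-butyldimethylsilyloxy)-4-methoxy-5-(2-methylbut-3-en-2-yl)phenyl]ethan-1-one
Conditions: p-ABSA, DBU, dry MeCN, 0 °C → rt, Ar, dark
Reagents that add atoms: 4-acetamidobenzenesulfonyl azide (p-ABSA), CC(=O)Nc1ccc(cc1)S(=O)(=O)N=[N+]=[N-]
Why: Regitz diazo transfer works directly, without prior activation, on benzyl aryl ketones because the doubly activated CH2 is acidic enough for DBU, and dry conditions protect the aryl silyl ethers from amidine-promoted cleavage.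

Step 11
Reactants: 15 2-diazo-1-[4-(tert-butyldimethylsilyloxy)-2-methoxyphenyl]-2-[2,3-bis(tert-butyldimethylsilyloxy)-4-methoxy-5-(2-methylbut-3-en-2-yl)phenyl]ethan-1-one
Product: 17 (3R)-7-(tert-butyldimethylsilyloxy)-3-[2,3-bis(tert-butyldimethylsilyloxy)-4-methoxy-5-(2-methylbut-3-en-2-yl)phenyl]chroman-4-one, via dirhodium carbene 16 (not isolated)
Conditions: Rh2(S-PTAD)4 (1 mol %), 4 Å MS, 2,2-dimethylbutane, reflux (50 °C), 15 added by syringe pump over 3 h (final concentration about 0.005 M), Ar
Reagents that add atoms: none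
Why: Rh2(S-PTAD)4 expels N2 from 15 and holds the resulting donor/acceptor carbene 16, whose carbon (the future C3) takes up one C–H bond of the ring-A methoxy group through a concerted, asynchronous three-centre transition state with hydride-transfer character, so that C2–C3 and C3–H are made in a single event. The closest known reaction types are the chroman-4-one-forming intramolecular C–H insertion of ortho-alkoxyaryl diazoketones under chiral dirhodium tetracarboxylates, the C–H insertion cyclisation of alpha-aryl-alpha-diazoketones and the insertion of donor/acceptor carbenes into methyl ethers, and what is extrapolated here is their meeting in one substrate. Ring C closes as a six-membered ring by 1,6-insertion (C3, C4, C4a, C8a, O1, C2), the only closure open on this side because the atom from which a five-membered ring would arise is O1 and bears no hydrogen, while O1 in turn activates the methyl C–H bonds by stabilising the positive charge that builds up on C2. C3 is the only new stereocentre and its configuration is fixed by the chiral pocket of the four phthalimido(adamantyl)acetate ligands, which leaves one face of the carbene open to the approaching C–H bond, in a neutral hydrocarbon medium in which the product cannot enolise. The step needs insertion to win over attack of O1 on the carbene, and this is secured because O1 is a weak donor (vinylogous ester oxygen), ylide formation is reversible and methyl is a poor migrating group for the 1,2-shift that would drain the ylide. On the ring-B side silicon in place of carbon on O2' removes the fast five-membered insertion that any alkyl ether would offer, the meta-placed vinyl group cannot reach the carbene within the molecule, and slow addition at high dilution holds back intermolecular cyclopropanation and carbene dimerisation.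

Step 12
Reactants: 17 (3R)-7-(tert-butyldimethylsilyloxy)-3-[2,3-bis(tert-butyldimethylsilyloxy)-4-methoxy-5-(2-methylbut-3-en-2-yl)phenyl]chroman-4-one
Product: 18 (3R)-3-[2,3-dihydroxy-4-methoxy-5-(2-methylbut-3-en-2-yl)phenyl]-7-hydroxychroman-4-one (CNP0134633.2)
Conditions: HF·pyridine, excess pyridine, THF, 0 °C, Ar; pH 7 buffer work-up
Reagents that add atoms: none
Why: Fluoride-driven cleavage of aryl silyl ethers in a weakly acidic, pyridine-buffered medium avoids the phenoxide or enolate formation that would racemise C3, and the buffered reagent does not add to the monosubstituted alkene.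

Compound list
1 | 2,3,4-trihydroxybenzaldehyde | O=Cc1ccc(O)c(O)c1O | starting material
2 | prenyl bromide (1-bromo-3-methylbut-2-ene) | CC(C)=CCBr | starting material
3 | 2,3-dihydroxy-4-(3-methylbut-2-en-1-yloxy)benzaldehyde | O=Cc1ccc(OCC=C(C)C)c(O)c1O | intermediate
4 | Claisen ortho-dienone, 5,6-dihydroxy-3-(2-methylbut-3-en-2-yl)-4-oxocyclohexa-1,5-diene-1-carbaldehyde (racemic, not isolated) | O=CC1=CC(C(C)(C)C=C)C(=O)C(O)=C1O | intermediate
5 | 2,3,4-trihydroxy-5-(2-methylbut-3-en-2-yl)benzaldehyde | O=Cc1cc(C(C)(C)C=C)c(O)c(O)c1O | intermediate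
6 | 2,3-dihydroxy-4-methoxy-5-(2-methylbut-3-en-2-yl)benzaldehyde | O=Cc1cc(C(C)(C)C=C)c(OC)c(O)c1O | intermediate
7 | 2,3-bis(tert-butyldimethylsilyloxy)-4-methoxy-5-(2-methylbut-3-en-2-yl)benzaldehyde | O=Cc1cc(C(C)(C)C=C)c(OC)c(O[Si](C)(C)C(C)(C)C)c1O[Si](C)(C)C(C)(C)C | intermediate
8 | 1-(2-methoxyethenyl)-2,3-bis(tert-butyldimethylsilyloxy)-4-methoxy-5-(2-methylbut-3-en-2-yl)benzene (E/Z mixture) | COC=Cc1cc(C(C)(C)C=C)c(OC)c(O[Si](C)(C)C(C)(C)C)c1O[Si](C)(C)C(C)(C)C | intermediate
9 | 2-[2,3-bis(tert-butyldimethylsilyloxy)-4-methoxy-5-(2-methylbut-3-en-2-yl)phenyl]acetaldehyde | O=CCc1cc(C(C)(C)C=C)c(OC)c(O[Si](C)(C)C(C)(C)C)c1O[Si](C)(C)C(C)(C)C | intermediate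
10 | 4-bromo-3-methoxyphenol | COc1cc(O)ccc1Br | starting material
11 | (4-bromo-3-methoxyphenoxy)(tert-butyl)dimethylsilane | COc1cc(O[Si](C)(C)C(C)(C)C)ccc1Br | intermediate
12 | [4-(tert-butyldimethylsilyloxy)-2-methoxyphenyl]magnesium bromide (not isolated) | COc1cc(O[Si](C)(C)C(C)(C)C)ccc1[Mg]Br | intermediate
13 | 1-[4-(tert-butyldimethylsilyloxy)-2-methoxyphenyl]-2-[2,3-bis(tert-butyldimethylsilyloxy)-4-methoxy-5-(2-methylbut-3-en-2-yl)phenyl]ethan-1-ol (racemic) | COc1cc(O[Si](C)(C)C(C)(C)C)ccc1C(O)Cc1cc(C(C)(C)C=C)c(OC)c(O[Si](C)(C)C(C)(C)C)c1O[Si](C)(C)C(C)(C)C | intermediate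
14 | 1-[4-(tert-butyldimethylsilyloxy)-2-methoxyphenyl]-2-[2,3-bis(tert-butyldimethylsilyloxy)-4-methoxy-5-(2-methylbut-3-en-2-yl)phenyl]ethan-1-one | COc1cc(O[Si](C)(C)C(C)(C)C)ccc1C(=O)Cc1cc(C(C)(C)C=C)c(OC)c(O[Si](C)(C)C(C)(C)C)c1O[Si](C)(C)C(C)(C)C | intermediate
15 | 2-diazo-1-[4-(tert-butyldimethylsilyloxy)-2-methoxyphenyl]-2-[2,3-bis(tert-butyldimethylsilyloxy)-4-methoxy-5-(2-methylbut-3-en-2-yl)phenyl]ethan-1-one | COc1cc(O[Si](C)(C)C(C)(C)C)ccc1C(=O)C(=[N+]=[N-])c1cc(C(C)(C)C=C)c(OC)c(O[Si](C)(C)C(C)(C)C)c1O[Si](C)(C)C(C)(C)C | intermediate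
16 | dirhodium carbene of 15 (not isolated; only the carbene-bearing rhodium atom is drawn, the rest of the Rh2(S-PTAD)4 core is implied) | COc1cc(O[Si](C)(C)C(C)(C)C)ccc1C(=O)C(=[Rh])c1cc(C(C)(C)C=C)c(OC)c(O[Si](C)(C)C(C)(C)C)c1O[Si](C)(C)C(C)(C)C | intermediate
17 | (3R)-7-(tert-butyldimethylsilyloxy)-3-[2,3-bis(tert-butyldimethylsilyloxy)-4-methoxy-5-(2-methylbut-3-en-2-yl)phenyl]chroman-4-one | C=CC(C)(C)c1cc([C@@H]2COc3cc(O[Si](C)(C)C(C)(C)C)ccc3C2=O)c(O[Si](C)(C)C(C)(C)C)c(O[Si](C)(C)C(C)(C)C)c1OC | intermediate
18 | (3R)-3-[2,3-dihydroxy-4-methoxy-5-(2-methylbut-3-en-2-yl)phenyl]-7-hydroxychroman-4-one | C=CC(C)(C)c1cc([C@@H]2COc3cc(O)ccc3C2=O)c(O)c(O)c1OC | target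

Total step count: 12. Longest linear sequence: 11 (steps 1–6 and 8–12, from 2,3,4-trihydroxybenzaldehyde).

Steps most likely to fail

1. Step 11. The carbene may be diverted by attack of O1 (oxonium ylide formation followed by methyl migration). Insertion into a primary C–H bond may be slow enough for dimerisation or intermolecular cyclopropanation to take over, or facial selectivity at C3 may be poor.
- The fallback sets out from 14 and comes back at 17.
- BCl3 in CH2Cl2 at −78 → 0 °C removes, under chelation to the C4 carbonyl, only the ring-A O-methyl group. This should give 1-[4-(tert-butyldimethylsilyloxy)-2-hydroxyphenyl]-2-[2,3-bis(tert-butyldimethylsilyloxy)-4-methoxy-5-(2-methylbut-3-en-2-yl)phenyl]ethan-1-one F1.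
- N,N-dimethylformamide dimethyl acetal in toluene at 90 °C supplies C2 and closes ring C to 7-(tert-butyldimethylsilyloxy)-3-[2,3-bis(tert-butyldimethylsilyloxy)-4-methoxy-5-(2-methylbut-3-en-2-yl)phenyl]chromen-4-one F2.
- Asymmetric transfer hydrogenation with RuCl[(R,R)-TsDPEN](p-cymene) in HCO2H/Et3N reduces the C2–C3 double bond. It then reduces the ketone under dynamic kinetic resolution of the base-labile C3 centre, to the cis-(3R,4R)-isoflavan-4-ol F3.
- Dess–Martin oxidation under neutral conditions restores the ketone and leaves C3 untouched, which gives 17.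

2. Step 2. The prenyl group may be lost by fragmentation, the side chain may rearrange further (abnormal Claisen), the new phenol may close onto the alkene, or the free catechol may degrade at 200 °C.
- The fallback sets out from 1 and comes back at 8. It installs the side chain by cross-coupling instead of a sigmatropic shift.
- Acidity-controlled methylation (MeI, Li2CO3, DMF) gives 2,3-dihydroxy-4-methoxybenzaldehyde F4.
- NBS in MeCN at 0 °C brominates the position para to the 2-OH and meta to the aldehyde, giving 5-bromo-2,3-dihydroxy-4-methoxybenzaldehyde F5.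
- TBSCl and i-Pr2NEt in DMF give 5-bromo-2,3-bis(tert-butyldimethylsilyloxy)-4-methoxybenzaldehyde F6.
- Wittig methoxymethylenation as in step 5 gives the bromo enol ether F7. This also masks the aldehyde, which an allylboronate would otherwise attack.
- A branched-selective Suzuki–Miyaura coupling follows, with prenylboronic acid pinacol ester, Pd(OAc)2, a bulky dialkylbiarylphosphine chosen for reaction through the gamma carbon of the allyl unit, and K3PO4 in THF/H2O at 40 °C. It places the 1,1-dimethylallyl group on C5 and gives 8.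

3. Step 3. Site selectivity may erode because the 4-OH is now flanked by the quaternary carbon, and over-methylation may occur.
- The fallback sets out from 3 and comes back at 7. It changes the order of events so that only one hydroxyl group is free when the methyl group is introduced.
- TBSCl and i-Pr2NEt in DMF convert 3 into 2,3-bis(tert-butyldimethylsilyloxy)-4-(3-methylbut-2-en-1-yloxy)benzaldehyde F8.
- Claisen rearrangement in PhNEt2 at 200 °C gives 2,3-bis(tert-butyldimethylsilyloxy)-4-hydroxy-5-(2-methylbut-3-en-2-yl)benzaldehyde F9.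
- Me3SiCHN2 in toluene/MeOH at rt methylates the single acidic phenol without a free phenoxide, so that silyl migration from O3 to O4 is not triggered. This gives 7.

Further compounds
F1 | step 11 | 1-[4-(tert-butyldimethylsilyloxy)-2-hydroxyphenyl]-2-[2,3-bis(tert-butyldimethylsilyloxy)-4-methoxy-5-(2-methylbut-3-en-2-yl)phenyl]ethan-1-one | Oc1cc(O[Si](C)(C)C(C)(C)C)ccc1C(=O)Cc1cc(C(C)(C)C=C)c(OC)c(O[Si](C)(C)C(C)(C)C)c1O[Si](C)(C)C(C)(C)C
F2 | step 11 | 7-(tert-butyldimethylsilyloxy)-3-[2,3-bis(tert-butyldimethylsilyloxy)-4-methoxy-5-(2-methylbut-3-en-2-yl)phenyl]chromen-4-one | C=CC(C)(C)c1cc(C2=COc3cc(O[Si](C)(C)C(C)(C)C)ccc3C2=O)c(O[Si](C)(C)C(C)(C)C)c(O[Si](C)(C)C(C)(C)C)c1OC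
F3 | step 11 | cis-(3R,4R)-7-(tert-butyldimethylsilyloxy)-3-[2,3-bis(tert-butyldimethylsilyloxy)-4-methoxy-5-(2-methylbut-3-en-2-yl)phenyl]chroman-4-ol | C=CC(C)(C)c1cc([C@@H]2COc3cc(O[Si](C)(C)C(C)(C)C)ccc3[C@@H]2O)c(O[Si](C)(C)C(C)(C)C)c(O[Si](C)(C)C(C)(C)C)c1OC
F4 | step 2 | 2,3-dihydroxy-4-methoxybenzaldehyde | COc1ccc(C=O)c(O)c1O
F5 | step 2 | 5-bromo-2,3-dihydroxy-4-methoxybenzaldehyde | COc1c(Br)cc(C=O)c(O)c1O
F6 | step 2 | 5-bromo-2,3-bis(tert-butyldimethylsilyloxy)-4-methoxybenzaldehyde | COc1c(Br)cc(C=O)c(O[Si](C)(C)C(C)(C)C)c1O[Si](C)(C)C(C)(C)C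
F7 | step 2 | 1-bromo-3,4-bis(tert-butyldimethylsilyloxy)-2-methoxy-5-(2-methoxyethenyl)benzene (E/Z mixture) | COC=Cc1cc(Br)c(OC)c(O[Si](C)(C)C(C)(C)C)c1O[Si](C)(C)C(C)(C)C
F8 | step 3 | 2,3-bis(tert-butyldimethylsilyloxy)-4-(3-methylbut-2-en-1-yloxy)benzaldehyde | O=Cc1ccc(OCC=C(C)C)c(O[Si](C)(C)C(C)(C)C)c1O[Si](C)(C)C(C)(C)C
F9 | step 3 | 2,3-bis(tert-butyldimethylsilyloxy)-4-hydroxy-5-(2-methylbut-3-en-2-yl)benzaldehyde | O=Cc1cc(C(C)(C)C=C)c(O)c(O[Si](C)(C)C(C)(C)C)c1O[Si](C)(C)C(C)(C)C
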